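**Retrosynthetic overview**
1. Target 5 is a saturated 33-membered lactone (one ester, 31 ring CH2). Retro-hydrogenation gives macrocyclic alkene 4; the alkene position is free to choose because it is erased at the end.
2. Alkene 4 is opened by a ring-closing-metathesis disconnection at C23=C24 to the open-chain diene ester 3 (ethylene is lost: 23 + 11 − 2 = 32 ring carbons).
3. Ester 3 is disconnected at the ester C–O bond to tricos-22-enoic acid 1 and undec-10-en-1-ol 2.
4. There is only one ring: it is formed in step 2 (metathesis) and saturated in step 3.

Assumption: the SMILES is read as the lactone with 31 ring CH2 groups (C32H62O2, 32-dotriacontanolide). It has no stereocentre, so "single enantiomer" means the achiral compound as drawn. Tricos-22-enoic acid (ω-tricosenoic acid) and undec-10-en-1-ol are taken as catalogue compounds.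

**Route**

Step 1
Reactants: 1 tricos-22-enoic acid; 2 undec-10-en-1-ol
Product: 3 undec-10-en-1-yl tricos-22-enoate
Conditions: DCC (1.1 equiv), DMAP (0.1 equiv), CH2Cl2, 0 °C to rt, 12 h; filter, chromatography
Reagents that add atoms: none
Why: Steglich esterification, in which the carbodiimide activates the acid and DMAP transfers the acyl group to the unhindered primary alcohol while both terminal alkenes stay untouched; no stereocentre is formed.

Step 2
Reactants: 3 undec-10-en-1-yl tricos-22-enoate
Product: 4 oxacyclotritriacont-23-en-2-one (E/Z mixture at C23=C24)
Conditions: second-generation Grubbs catalyst (H2IMes)(PCy3)Cl2Ru=CHPh (5 mol%), 1,4-benzoquinone (10 mol%), CH2Cl2 (1 mM, 3 added by syringe pump over 8 h), 40 °C, Ar sparge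
Reagents that add atoms: none
Why: Ring-closing metathesis of an α,ω-diene to a strain-free 33-membered ring, driven by loss of ethylene and favoured over oligomerisation by high dilution, with benzoquinone suppressing double-bond migration that would give ring-contracted homologues; the E/Z ratio is irrelevant and no stereocentre is formed.

Step 3
Reactants: 4 oxacyclotritriacont-23-en-2-one (E/Z mixture)
Product: 5 oxacyclotritriacontan-2-one (32-dotriacontanolide)
Conditions: H2 (1 atm), 10% Pd/C, EtOAc, rt, 6 h; filter through Celite
Reagents that add atoms: none
Why: Heterogeneous catalytic hydrogenation of an isolated 1,2-disubstituted alkene, to which the lactone is inert, so both alkene isomers converge on the same saturated achiral macrolide.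

**Compound list**
1 | tricos-22-enoic acid (22-tricosenoic acid), CH2=CH(CH2)20CO2H | C=CCCCCCCCCCCCCCCCCCCCCCC(=O)O | starting material
2 | undec-10-en-1-ol, CH2=CH(CH2)9OH | C=CCCCCCCCCCO | starting material
3 | undec-10-en-1-yl tricos-22-enoate (acyclic diene ester, no stereocentre) | C=CCCCCCCCCCCCCCCCCCCCCCC(=O)OCCCCCCCCCC=C | intermediate
4 | oxacyclotritriacont-23-en-2-one (33-membered unsaturated lactone, E/Z mixture, no stereocentre) | O=C1CCCCCCCCCCCCCCCCCCCCC=CCCCCCCCCCO1 | intermediate
5 | oxacyclotritriacontan-2-one (32-dotriacontanolide, achiral) | O=C1CCCCCCCCCCCCCCCCCCCCCCCCCCCCCCCO1 | target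

**Totals**
Total step count: 3. Longest linear sequence: 3.

**Steps most likely to fail, with fallbacks**

Step 2 (macrocyclic metathesis) is the most at risk. Acyclic oligomers may dominate, or double-bond migration may give ring-contracted homologues that cannot be separated from 4. The fallback closes the ring at the ester C–O bond instead of at the C=C bond. It sets out from 1 and 2. Cross-metathesis of acid 1 with alcohol 2 (4 equiv) using the second-generation Grubbs catalyst (H2IMes)(PCy3)Cl2Ru=CHPh in CH2Cl2 at 40 °C needs no dilution and gives (E/Z)-32-hydroxydotriacont-22-enoic acid F2. The diol and diacid homodimers are removed by acid–base extraction and chromatography. Yamaguchi activation with 2,4,6-trichlorobenzoyl chloride and Et3N in THF gives 32-hydroxydotriacont-22-enoic 2,4,6-trichlorobenzoic anhydride F3. Slow addition of this to DMAP in refluxing toluene (about 1 mM) effects macrolactonisation to 4, where the fallback comes back to the route.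

Step 3 (hydrogenation) is next. Residual ruthenium or phosphine from step 2 can poison Pd/C, and any unreduced 4 co-elutes with 5. The fallback replaces heterogeneous catalysis by a stoichiometric, metal-free diimide reduction. It sets out from 4. p-Toluenesulfonyl hydrazide (excess) and NaOAc in refluxing THF/water generate diimide F4 in the flask. Diimide transfers H2 to the C=C bond in a concerted step, cannot isomerise the alkene or touch the lactone, and gives 5, where the fallback comes back to the route.

Step 1 (Steglich esterification) is the least at risk. The concerns are N-acylurea formation and traces of urea that are hard to remove from the waxy ester. The fallback forms the ester by O-alkylation of the carboxylate (SN2) instead of acyl substitution. It sets out from 2. MsCl and Et3N in CH2Cl2 at 0 °C give undec-10-en-1-yl methanesulfonate F1. This is heated with acid 1 and Cs2CO3 in DMF at 50 °C, and the cesium salt of 1 displaces the mesylate to give 3, where the fallback comes back to the route.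

**Further compounds**
F1 | step 1 | undec-10-en-1-yl methanesulfonate | C=CCCCCCCCCCOS(C)(=O)=O
F2 | step 2 | (E/Z)-32-hydroxydotriacont-22-enoic acid | OCCCCCCCCCC=CCCCCCCCCCCCCCCCCCCCCCC(=O)O
F3 | step 2 | 32-hydroxydotriacont-22-enoic 2,4,6-trichlorobenzoic anhydride (E/Z) | OCCCCCCCCCC=CCCCCCCCCCCCCCCCCCCCCCC(=O)OC(=O)c1c(Cl)cc(Cl)cc1Cl
F4 | step 3 | diimide (diazene) | N=N
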